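The earlier runs and the new flask are calculated for an exercise; the scatter is artificial.

The flask to choose is the one whose target comes through the 5.0 h best, so the loss of target is reckoned first and its formation second.

| flask | substrate | temperature | remark | time |
|---|---|---|---|---|
| winter | 0.25 M | 55 °C | run made earlier |  |
| dawn | 0.38 M | 105 °C | run made earlier |  |
| theta | 0.50 M | 150 °C |  | 5.0 h |
| zeta | 0.50 M | 120 °C |  | 5.0 h |
| eta | 0.50 M | 90 °C |  | 5.0 h |
| alpha | 0.50 M | 60 °C |  | 5.0 h |

| run | time / h | target / % | substrate / % |
|---|---|---|---|
| winter | 40.0 | 98.5 | 0 |
| winter | 60.0 | 99.6 | 0 |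
| winter | 96.0 | 97.3 | 0 |
| winter | 144 | 96.3 | 0 |
| winter | 288 | 90.3 | 0.9 |
| winter | 480 | 86.2 | 0 |
| dawn | 3.00 | 65.5 | 0 |
| dawn | 5.00 | 47.4 | 1.2 |
| dawn | 8.00 | 30.9 | 0 |
| dawn | 12.0 | 18.5 | 0.9 |
| dawn | 25.0 | 0.9 | 0 |
| dawn | 40.0 | 0.3 | 0.5 |

(readings scatter by 1 percentage point)

- the best flask by amount of target, in percent of the substrate charged; "all alike" if 1.5 percentage points covers them all (theta / zeta / eta / alpha / all alike)
- amount of target at the end, in percent of the substrate charged, theta
- amount of target at the end, in percent of the substrate charged, zeta
- amount of target at the end, in percent of the substrate charged, eta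
- amount of target at the end, in percent of the substrate charged, alpha



1. Both runs show substrate at the scatter level from their earliest readings while target falls, so the fall is read as a first-order follow-up reaction of target. The winter run gives k = 3.03 × 10⁻⁴ h⁻¹ and the dawn run gives 0.140 h⁻¹. Dividing one constant by the other removes the clock, and with the two temperatures the ratio gives 127 kJ mol⁻¹. This is the loss energy, the activation energy of the loss of target, read from these readings.

2. The loss energy gives a survival share, exp(−kt): the part of target present from time zero that still stands after time t. Target formed later has been exposed for less than t, so a finished flask may lie a little above this share. For 5.0 h the share is 99.7 % in alpha, 87.5 % in eta and 3.81 % in zeta, and lower still in theta.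

3. Objection: a survival share stands near the yield when formation ends early in the run, and the winter run has no reading before 40.0 h. Its substrate reading there, 0 % with scatter 1 percentage point, gives formation, taken as one first-order step, a floor of 0.115 h⁻¹ at 55 °C. Over 5.0 h that floor converts 43.7 %, so alpha's survival share is no estimate yet.

4. Objection: the floor belongs to another temperature. No reading measures how formation speeds up, so the loss energy is borrowed as a working guess. The floor becomes 0.231 h⁻¹ in alpha, converting 68.5 %. In eta it becomes 10.1 h⁻¹, whose time 1/k is far shorter than the run.

5. A floor is not a rate, so alpha may still lie higher. This reckoning commits to eta at about its survival share, because its formation time is short against 5.0 h, and it takes eta as the best flask.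

The forecast differs in that choice: “Alpha is still the likeliest best”. It gives 0 % for theta, 3.6 % for zeta, 86.5 % for eta and 96 % for alpha.

The simulation gives eta as the best flask, with 87.6 %. Theta holds 0 % and zeta 3.21 %, while alpha holds 47.2 %, which is 49 points below the forecast.

    substrate → intermediate A (k = 0.277 h⁻¹, Ea = 108 kJ mol⁻¹)
    intermediate A → intermediate B (k = 0.667 h⁻¹, Ea = 110 kJ mol⁻¹)
    intermediate B → intermediate C (k = 4.32 h⁻¹, Ea = 109 kJ mol⁻¹)
    intermediate C → target (k = 1.21 h⁻¹, Ea = 108 kJ mol⁻¹)
    target → over-reaction product (k = 6.31 × 10⁻⁴ h⁻¹, Ea = 127 kJ mol⁻¹)
    (constants at 60 °C)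

At 5.00 h, alpha still holds substrate at 25.0 %. Put on alpha at 50.0 h, the loss energy gives a survival share of 97.0 %, and that flask then holds 97.3 % of target.

For a flask like eta kept at 75 °C, the loss energy gives a survival share of 97.8 %. The computed flask holds 98.1 % of target, with substrate at 0.059 %.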